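**Retrosynthetic overview**
1. The target (19) ⇐ its deca-O-methyl ether 18; all ten methyl ethers are cleaved last.
2. Second dihydrobenzofuran (C2′–O bond, C2′/C3′) ⇐ o-hydroxy-triarylethylene 17 by a chiral-acid 5-endo hydroalkoxylation.
3. 17 ⇐ Heck union of bromo-dihydrobenzofuran 7 (east) with 1,1-diarylethylene 16 (west, carries the stilbene).
4. First dihydrobenzofuran (C2–O bond, C2/C3) in 7 ⇐ the same C–O cyclisation on carbinol 5, made by acylation of phenol 1 with acid 2 and addition of Grignard 4.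
5. 16 ⇐ aldehyde 8 + Grignard 4 (ketone), chelation-controlled mono-demethylation, Heck with styrene 13, methylenation. Ring order: east ring first, west ring second.

Assumption: the sense of induction of the new chiral-acid cyclisation cannot be predicted; the route is written for the catalyst enantiomer that gives the (R,R) ring.

**Step 1**
Reactants: 1 4-bromo-3-methoxyphenol; 2 (2,4-dimethoxyphenyl)acetic acid
Product: 3 1-(5-bromo-2-hydroxy-4-methoxyphenyl)-2-(2,4-dimethoxyphenyl)ethan-1-one
Conditions: BF3·OEt2 (neat, 6 equiv), 85 °C, 3 h; aq NaOAc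
Reagents that add atoms: none
Why: BF3-mediated Friedel–Crafts acylation (O-acylation/Fries rearrangement, the standard deoxybenzoin synthesis) goes to the one unhindered position ortho to OH and para to OMe, because the para position of the phenol is blocked by Br.

**Step 2**
Reactants: 3 the ketone from step 1; 4 3,5-dimethoxyphenylmagnesium chloride (commercial 1.0 M THF solution)
Product: 5 racemic 4-bromo-2-[1-(3,5-dimethoxyphenyl)-2-(2,4-dimethoxyphenyl)-1-hydroxyethyl]-5-methoxyphenol
Conditions: 4 (3.5 equiv), LaCl3·2LiCl (1 equiv), THF, 0 °C → rt; aq NH4Cl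
Reagents that add atoms: none
Why: Grignard 1,2-addition to the chelated o-hydroxyaryl ketone (the first equivalent forms the phenoxide, LaCl3·2LiCl suppresses enolisation); the carbinol centre is racemic and is erased in step 3.

**Step 3**
Reactants: 5 the tertiary carbinol
Product: 7 (2R,3R)-5-bromo-2-(2,4-dimethoxyphenyl)-3-(3,5-dimethoxyphenyl)-6-methoxy-2,3-dihydro-1-benzofuran, via triarylethylene phenol 6 (not isolated)
Conditions: chiral IDPi acid (BINOL-derived imidodiphosphorimidate, 3,3′-bis[3,5-(CF3)2C6H3], N-triflyl; 5 mol %, the enantiomer that gives (2R,3R)-7), 5 Å MS, CHCl3/cyclohexane 1:1, 0.02 M, −20 °C → rt; recrystallise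
Reagents that add atoms: none
Why: Proposed new method: the confined chiral Brønsted acid dehydrates the carbinol (E1) to alkene 6, reversibly protonates C3 to a 2,4-dimethoxybenzylic cation ion-paired with the chiral anion, and the ortho-phenol (hydrogen-bonded to that anion) closes the ring in an enantio-determining 5-endo C–O bond formation anti to the C3 aryl, giving the trans (2R,3R) ring, while protonation at the other alkene carbon is non-productive and only equilibrates E/Z; the closest known reaction types are IDPi-catalysed asymmetric intramolecular hydroalkoxylation of alkenes, chiral-phosphoric-acid additions to quinone methides and the acid-mediated cis/trans equilibration of 2-aryl-dihydrobenzofurans through the same cation.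

**Step 4**
Reactants: 8 4-bromo-2,6-dimethoxybenzaldehyde; 4 3,5-dimethoxyphenylmagnesium chloride
Product: 10 (4-bromo-2,6-dimethoxyphenyl)(3,5-dimethoxyphenyl)methanone, via magnesium alkoxide 9 (not isolated)
Conditions: 4 (1.05 equiv), THF, 0 °C; then PhCHO (2 equiv), rt → 40 °C; aq NH4Cl
Reagents that add atoms: none
Why: Grignard addition followed in the same pot by magnesium-Oppenauer oxidation (hydride transfer from the diarylmethoxide to benzaldehyde) gives the non-enolisable benzophenone directly.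

**Step 5**
Reactants: 10 the benzophenone
Product: 11 (4-bromo-2-hydroxy-6-methoxyphenyl)(3,5-dimethoxyphenyl)methanone
Conditions: BCl3 (1.3 equiv), CH2Cl2, −78 → 0 °C; aq HCl
Reagents that add atoms: none
Why: Chelation-controlled Lewis-acid ether cleavage: only a methoxy ortho to the carbonyl forms the six-membered boron chelate, and once one is cleaved the carbonyl is tied up, so the second ortho-OMe and the remote OMe groups stay.

**Step 6**
Reactants: 12 2,4-dimethoxybenzaldehyde
Product: 13 1-ethenyl-2,4-dimethoxybenzene (2,4-dimethoxystyrene)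
Conditions: Ph3PCH3Br (1.2 equiv), KOtBu (1.2 equiv), THF, 0 °C → rt
Reagents that add atoms: methyltriphenylphosphonium bromide, C[P+](c1ccccc1)(c1ccccc1)c1ccccc1.[Br-]
Why: Wittig methylenation of an aromatic aldehyde.

**Step 7**
Reactants: 11 the bromo-hydroxybenzophenone; 13 2,4-dimethoxystyrene
Product: 14 {4-[(E)-2-(2,4-dimethoxyphenyl)ethenyl]-2-hydroxy-6-methoxyphenyl}(3,5-dimethoxyphenyl)methanone
Conditions: Pd(OAc)2 (3 mol %), P(o-tol)3 (7 mol %), Et3N, DMF, 100 °C
Reagents that add atoms: none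
Why: Mizoroki–Heck reaction of the aryl bromide (activated by the para carbonyl) with the styrene gives the E-stilbene by syn-insertion and syn-β-hydride elimination.

**Step 8**
Reactants: 14 the stilbene ketone
Product: 16 5-[(E)-2-(2,4-dimethoxyphenyl)ethenyl]-2-[1-(3,5-dimethoxyphenyl)ethenyl]-3-methoxyphenol, via tertiary carbinol 15 (not isolated)
Conditions: MeMgBr (4 equiv), THF, 0 → 40 °C; aq NH4Cl; then PPTS (5 mol %), PhMe, 40 °C, dilute
Reagents that add atoms: methylmagnesium bromide, C[Mg]Br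
Why: Grignard addition to the non-enolisable o-hydroxybenzophenone and mild E1 dehydration of the doubly benzylic carbinol, the standard route to 2-(1-arylvinyl)phenols.

**Step 9**
Reactants: 7 the bromo-dihydrobenzofuran; 16 the 1,1-diarylethylene (1.2 equiv)
Product: 17 2-{2-[(2R,3R)-2-(2,4-dimethoxyphenyl)-3-(3,5-dimethoxyphenyl)-6-methoxy-2,3-dihydro-1-benzofuran-5-yl]-1-(3,5-dimethoxyphenyl)ethenyl}-5-[(E)-2-(2,4-dimethoxyphenyl)ethenyl]-3-methoxyphenol (E/Z mixture at the triaryl alkene)
Conditions: Pd2(dba)3 (2.5 mol %), [HP(t-Bu)3]BF4 (10 mol %), Cy2NMe (2 equiv), dioxane, 100 °C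
Reagents that add atoms: none
Why: Mizoroki–Heck arylation of the terminal 1,1-diarylethylene (the internal stilbene is far less reactive) gives the triarylethylene, whose E/Z ratio is irrelevant because step 10 equilibrates it.

**Step 10**
Reactants: 17 the o-hydroxy-triarylethylene
Product: 18 deca-O-methyl ether of the target, (2R,3R,2′R,3′R)
Conditions: chiral IDPi acid of step 3 (5 mol %, the enantiomer that gives 18), 5 Å MS, CHCl3/cyclohexane 1:1, 0.01 M, −20 °C → rt
Reagents that add atoms: none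
Why: Proposed new method: the same chiral-acid 5-endo hydroalkoxylation as in step 3, here with the cation at C2′ stabilised by the ortho-methoxy/para-alkoxy ring of the first dihydrobenzofuran and closed by the one free phenol in an enantio-determining C–O bond formation that sets trans-(2′R,3′R) under catalyst control (the existing centres are remote, and any acid opening of the first ring re-closes to the same trans isomer); the closest known reaction types are IDPi-catalysed asymmetric intramolecular hydroalkoxylation and chiral-acid additions to quinone methides.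

**Step 11**
Reactants: 18 deca-O-methyl ether of the target
Product: 19 target
Conditions: BBr3 (30 equiv), CH2Cl2, −78 °C → rt; MeOH, then aq NaHCO3
Reagents that add atoms: none
Why: Lewis-acid ether cleavage (BBr3 demethylation) of all ten aryl methyl ethers; reversible opening of the 2-aryl-dihydrobenzofurans re-closes to the favoured trans rings and the C3/C3′ centres are not ionisable, so all four centres are kept.

**Compound list**
1 | 4-bromo-3-methoxyphenol | COc1cc(O)ccc1Br | starting material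
2 | (2,4-dimethoxyphenyl)acetic acid | COc1ccc(CC(=O)O)c(OC)c1 | starting material
3 | 1-(5-bromo-2-hydroxy-4-methoxyphenyl)-2-(2,4-dimethoxyphenyl)ethan-1-one | COc1ccc(CC(=O)c2cc(Br)c(OC)cc2O)c(OC)c1 | intermediate
4 | 3,5-dimethoxyphenylmagnesium chloride | COc1cc(OC)cc([Mg]Cl)c1 | starting material
5 | racemic 4-bromo-2-[1-(3,5-dimethoxyphenyl)-2-(2,4-dimethoxyphenyl)-1-hydroxyethyl]-5-methoxyphenol | COc1ccc(CC(O)(c2cc(OC)cc(OC)c2)c2cc(Br)c(OC)cc2O)c(OC)c1 | intermediate
6 | 4-bromo-2-[1-(3,5-dimethoxyphenyl)-2-(2,4-dimethoxyphenyl)ethenyl]-5-methoxyphenol (E/Z mixture) | COc1ccc(C=C(c2cc(OC)cc(OC)c2)c2cc(Br)c(OC)cc2O)c(OC)c1 | intermediate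
7 | (2R,3R)-5-bromo-2-(2,4-dimethoxyphenyl)-3-(3,5-dimethoxyphenyl)-6-methoxy-2,3-dihydro-1-benzofuran | COc1cc(OC)cc([C@@H]2c3cc(Br)c(OC)cc3O[C@H]2c2ccc(OC)cc2OC)c1 | intermediate
8 | 4-bromo-2,6-dimethoxybenzaldehyde | COc1cc(Br)cc(OC)c1C=O | starting material
9 | chloromagnesium (4-bromo-2,6-dimethoxyphenyl)(3,5-dimethoxyphenyl)methanolate (racemic) | COc1cc(OC)cc(C(O[Mg]Cl)c2c(OC)cc(Br)cc2OC)c1 | intermediate
10 | (4-bromo-2,6-dimethoxyphenyl)(3,5-dimethoxyphenyl)methanone | COc1cc(OC)cc(C(=O)c2c(OC)cc(Br)cc2OC)c1 | intermediate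
11 | (4-bromo-2-hydroxy-6-methoxyphenyl)(3,5-dimethoxyphenyl)methanone | COc1cc(OC)cc(C(=O)c2c(O)cc(Br)cc2OC)c1 | intermediate
12 | 2,4-dimethoxybenzaldehyde | COc1ccc(C=O)c(OC)c1 | starting material
13 | 1-ethenyl-2,4-dimethoxybenzene | COc1ccc(C=C)c(OC)c1 | intermediate
14 | {4-[(E)-2-(2,4-dimethoxyphenyl)ethenyl]-2-hydroxy-6-methoxyphenyl}(3,5-dimethoxyphenyl)methanone | COc1ccc(/C=C/c2cc(O)c(C(=O)c3cc(OC)cc(OC)c3)c(OC)c2)c(OC)c1 | intermediate
15 | racemic 2-[1-(3,5-dimethoxyphenyl)-1-hydroxyethyl]-5-[(E)-2-(2,4-dimethoxyphenyl)ethenyl]-3-methoxyphenol | COc1ccc(/C=C/c2cc(O)c(C(C)(O)c3cc(OC)cc(OC)c3)c(OC)c2)c(OC)c1 | intermediate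
16 | 5-[(E)-2-(2,4-dimethoxyphenyl)ethenyl]-2-[1-(3,5-dimethoxyphenyl)ethenyl]-3-methoxyphenol | COc1ccc(/C=C/c2cc(O)c(C(=C)c3cc(OC)cc(OC)c3)c(OC)c2)c(OC)c1 | intermediate
17 | 2-{2-[(2R,3R)-2-(2,4-dimethoxyphenyl)-3-(3,5-dimethoxyphenyl)-6-methoxy-2,3-dihydro-1-benzofuran-5-yl]-1-(3,5-dimethoxyphenyl)ethenyl}-5-[(E)-2-(2,4-dimethoxyphenyl)ethenyl]-3-methoxyphenol (E/Z mixture at the triaryl alkene) | COc1cc(OC)cc([C@@H]2c3cc(C=C(c4cc(OC)cc(OC)c4)c4c(O)cc(/C=C/c5ccc(OC)cc5OC)cc4OC)c(OC)cc3O[C@H]2c2ccc(OC)cc2OC)c1 | intermediate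
18 | deca-O-methyl ether of the target, (2R,3R,2′R,3′R) | COc1cc(OC)cc([C@@H]2c3cc([C@@H]4Oc5cc(/C=C/c6ccc(OC)cc6OC)cc(OC)c5[C@H]4c4cc(OC)cc(OC)c4)c(OC)cc3O[C@H]2c2ccc(OC)cc2OC)c1 | intermediate
19 | target | Oc1cc(O)cc([C@@H]2c3cc([C@@H]4Oc5cc(/C=C/c6ccc(O)cc6O)cc(O)c5[C@H]4c4cc(O)cc(O)c4)c(O)cc3O[C@H]2c2ccc(O)cc2O)c1 | target

**Step count**
Total steps: 11. Longest linear sequence: 7 (steps 4, 5, 7, 8, 9, 10, 11).

**Three steps most likely to fail**

Step 3 (proposed new method, first use). If the chiral-acid cyclisation of 5 gives low ee or side products, the east ring is made by known donor/donor-carbene C–H insertion chemistry, setting out from 1 and coming back to the route at 7. TiCl4-mediated ortho-acylation of 1 with 3,5-dimethoxybenzoyl chloride gives (5-bromo-2-hydroxy-4-methoxyphenyl)(3,5-dimethoxyphenyl)methanone F1. Mitsunobu etherification with 2,4-dimethoxybenzyl alcohol gives {5-bromo-2-[(2,4-dimethoxyphenyl)methoxy]-4-methoxyphenyl}(3,5-dimethoxyphenyl)methanone F2, and hydrazine hydrate converts it into the benzophenone hydrazone F3. MnO2 oxidises this to the diaryldiazomethane F4, which with Rh2(R-PTAD)4 (or its antipode) inserts enantioselectively into the benzylic ether C–H to give the cis-(2S,3R)-dihydrobenzofuran F5. TFA in CH2Cl2 then epimerises C2 alone through the 2,4-dimethoxybenzylic cation and delivers trans-(2R,3R) 7.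

Step 10 (proposed new method, late-stage use). If catalyst control fails on the large substrate, the fallback sets out from 17 and comes back at 18. It gives up asymmetric catalysis and uses an established achiral Brønsted-acid cyclisation of the o-hydroxystilbene type (HNTf2 or TsOH, 5 mol %, CH2Cl2, −40 → 0 °C) under thermodynamic control. Both trans rings form, so the enantiopure substrate gives 18 together with its (2R,3R,2′S,3′S)-diastereomer F7, and the two are separated by ordinary preparative HPLC.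

Step 9 (Heck union of an electron-rich aryl bromide with a hindered 1,1-diarylethylene). The fallback sets out from 7, uses ketone 14 in place of 16 (so step 8 is skipped), and comes back at 17. Bromine–lithium exchange on 7 (n-BuLi, THF, −78 °C) and quenching with DMF gives (2R,3R)-2-(2,4-dimethoxyphenyl)-3-(3,5-dimethoxyphenyl)-6-methoxy-2,3-dihydro-1-benzofuran-5-carbaldehyde F6. A McMurry cross-coupling of F6 with benzophenone 14 (TiCl4, Zn, pyridine, THF, reflux) gives triarylethylene 17 directly.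

**Further compounds**
F1 | step 3 | (5-bromo-2-hydroxy-4-methoxyphenyl)(3,5-dimethoxyphenyl)methanone | COc1cc(OC)cc(C(=O)c2cc(Br)c(OC)cc2O)c1
F2 | step 3 | {5-bromo-2-[(2,4-dimethoxyphenyl)methoxy]-4-methoxyphenyl}(3,5-dimethoxyphenyl)methanone | COc1cc(OC)cc(C(=O)c2cc(Br)c(OC)cc2OCc2ccc(OC)cc2OC)c1
F3 | step 3 | hydrazone of F2, {[5-bromo-2-[(2,4-dimethoxyphenyl)methoxy]-4-methoxyphenyl](3,5-dimethoxyphenyl)methylidene}hydrazine | NN=C(c1cc(OC)cc(OC)c1)c1cc(Br)c(OC)cc1OCc1ccc(OC)cc1OC
F4 | step 3 | 1-bromo-5-[diazo(3,5-dimethoxyphenyl)methyl]-4-[(2,4-dimethoxyphenyl)methoxy]-2-methoxybenzene | [N-]=[N+]=C(c1cc(OC)cc(OC)c1)c1cc(Br)c(OC)cc1OCc1ccc(OC)cc1OC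
F5 | step 3 | (2S,3R)-5-bromo-2-(2,4-dimethoxyphenyl)-3-(3,5-dimethoxyphenyl)-6-methoxy-2,3-dihydro-1-benzofuran (cis) | COc1cc(OC)cc([C@@H]2c3cc(Br)c(OC)cc3O[C@@H]2c2ccc(OC)cc2OC)c1
F6 | step 9 | (2R,3R)-2-(2,4-dimethoxyphenyl)-3-(3,5-dimethoxyphenyl)-6-methoxy-2,3-dihydro-1-benzofuran-5-carbaldehyde | COc1cc(OC)cc([C@@H]2c3cc(C=O)c(OC)cc3O[C@H]2c2ccc(OC)cc2OC)c1
F7 | step 10 | (2R,3R,2′S,3′S)-diastereomer of the deca-O-methyl ether of the target | COc1cc(OC)cc([C@@H]2c3cc([C@H]4Oc5cc(/C=C/c6ccc(OC)cc6OC)cc(OC)c5[C@@H]4c4cc(OC)cc(OC)c4)c(OC)cc3O[C@H]2c2ccc(OC)cc2OC)c1
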